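## Structural features

The target is a tricyclic sesquiterpenoid ester. A cyclohexane (ring A: C5, C6, C7, C8, C9, C10, eudesmane numbering) is fused through the C5–C10 bond to a second carbocycle (ring B: C1, C2, C3, C4, C5, C10) whose C1 and C4 are tied by an oxygen atom, so ring B is a 7-oxabicyclo[2.2.1]heptane. The fusion is trans with respect to that bicycle: C9 is exo (on the side of the oxygen bridge) and C6 is endo, which twists ring A and strains the skeleton. Six stereocentres are contiguous: the ether bridgeheads C1 (CH) and C4 (fully substituted, methyl C15), the all-carbon quaternary C10 (methyl C14, endo), the ring-fusion methine C5 (H exo), the carbinol C6 with the 4-methoxybenzoate, and C7 with the isopropyl group; ester, isopropyl and H5 are mutually cis and trans to C14. Fragile points are the aryl ester (bases, hydrides, organometallics), the tertiary C4–O ether bond (strong acid) and, in any intermediate with a C6 carbonyl, the C5–H bond, because enolisation there lets the trans fusion relax to the cis isomer. The real difficulty is the trans C5–C10 junction between two fully substituted carbons (C4 and C10), together with the C6/C7 configuration on a ring that is hindered on both faces. The key step uses the fact that the C5–C10 bond belongs both to ring A and to the oxolane ring (O, C1, C10, C5, C4) of the oxanorbornane: moving C10 from C6 to C5 in a cyclopentanol-fused 8-oxabicyclo[3.2.1]octane forms both ring systems and both ring-fusion stereocentres at once.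

## Logic of the disconnections

24 ⇒ 22 + 23. The alkyl–oxygen bond C6–O of the ester is cut. The aryl ester is the group least tolerant of the earlier chemistry, so it comes last. The hydroxyl that steers the C7 hydrogenation must sit on the face opposite to the final ester, so an inverting esterification fits. The demand is an SN2 displacement at a hindered secondary carbinol next to a cis isopropyl group.

22 ⇒ 21. The C7–H and C11–H bonds are removed to give the C7=C11 alkene. This deletes the C7 stereocentre, which the neighbouring C6 hydroxyl can set by directed hydrogenation. The demand is that the C6 hydroxyl of 21 lies on the β face, the face on which H7 must arrive.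

21 ⇒ 20. The C6–H bond is removed to give the conjugated ketone, the direct product of the skeletal shift. The forward reduction must be 1,2-selective, come from the α face, and not enolise C5.

20 ⇒ 19. The C5–C10 bond is cut and C10 is reconnected to C6, with a sulfonate on C5 and a hydroxyl on C6. Because C5–C10 is common to ring A and the oxolane, this one retro-shift turns the strained trans-fused tricycle into an unstrained cis-fused cyclopentanol on an 8-oxabicyclo[3.2.1]octane, the skeleton that a furan [4+3] cycloaddition delivers. Two ring-fusion stereocentres are exchanged for chair stereochemistry. The forward step demands an equatorial C5–O bond, an axial C9 on C10 and an axial C6–O, and a base that does not enolise the product.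

19 ⇒ 18 ⇒ 16 (through 17). The S–O bond is cut, then the C6–C7 bond. Adding a C7 vinyl anion to the C6 ketone makes the tertiary carbinol, the cyclopentane and the isopropylidene in one step. The demand is halogen–metal exchange in the presence of a ketone, closure from the face of the axial tether, and a masked C5 oxygen.

16 ⇒ 14 ⇒ 12 (through 15 and 13). The C5–O bond is cut. C5 is the only enolisable position of 12, so enolate oxidation has no regiochemical question. The electrophile is expected to enter axially, so the equatorial configuration must come from equilibration, driven by the 1,3-diaxial contact with C9.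

12 ⇒ 6 + 10 (through 11). The C9–C10 bond is cut. Axial alkylation of the bicyclic enolate sets the quaternary C10 and makes the route convergent. The tetrasubstituted enolate must be formed regiospecifically, which is why 6 is made from 5 under thermodynamic control, and substitution must beat elimination of the iodide.

10 ⇒ 9 ⇒ 7 (through 8). The C–I bond and then the vinylic C–Br bond are cut, back to a commercial homoprenyl bromide. The forward bromination–dehydrobromination must eliminate toward the bromine-bearing carbon.

5 ⇒ 4 ⇒ 3 ⇒ 1 + 2. The enantiomers are separated at 4, two C–H bonds are removed to give 3, and the C1–C10 and C4–C5 bonds are cut ([4+3]). This reaches two commercial compounds. The demand is that the methyl-bearing cation terminus bonds to the unsubstituted furan carbon. Resolution is placed here so that only inexpensive material is discarded.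

## Other disconnections considered

Alternative 1: The cut is the C3–C4 bond of ring B. Forward, the diazoketone A1 (an oxolane O, C1, C10, C5, C4 trans-fused to a finished ring A with ester and isopropyl in place) would be treated with Rh2(OAc)4. The carbenoid carbon C3 inserts into the C4–H bond on the same face of the oxolane with retention and closes ring B as the 7-oxanorbornan-2-one A2.
- In favour: the C–H bond is tertiary and activated by the ether oxygen, and C6 and C7 are set on an unstrained bicycle. A2 has no enolisable hydrogen at the ring fusion (its ketone is flanked by a bridgehead and a methylene), so the strained junction cannot epimerise once formed. On this point the alternative is better than the chosen plan, whose ketone 20 has an acidic C5–H.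
- Against: the insertion must reach across the oxolane to make a bicyclo[2.2.1] ring and competes with insertion into the C9 methylene and the C14 methyl, which are equally distant from the carbenoid. A1 has five stereocentres including the quaternary C10 and is no easier to make than 19. A2 carries an extra oxygen at C2 that must be removed without harming the aryl ester.
- Comparison: both plans form the oxanorbornane last. The chosen shift is stereospecific by geometry, whereas the insertion is site-selective only by electronics. In step count the alternative should be the longer one, although its last stages avoid the inversion at C6 and are equal or better there.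

Alternative 2: The cuts are C5–C6 and C4–O. Forward, Me2AlCl activates the aldehyde of the ring-B cyclohexenol A3; C5 of the C4=C5 alkene attacks C6 to close ring A, and the C1 hydroxyl captures the tertiary C4 cation to close the bridge. This gives the alcohol A4, which needs only acylation with 23.
- In favour: two rings and three stereocentres (C4, C5, C6) form in one operation from a monocyclic precursor, and the C6 oxygen arrives at the alcohol level with no reduction or inversion. On step economy and on the end game this alternative is the better one.
- Against: the strained trans-fused bicycle must be closed by trapping a cation, which is reversible under Lewis acid and competes with proton loss from C3 or C15 (the usual ene-type outcome). The free hydroxyl reacts with the aluminium reagent, the aldehyde α-carbon C7 can epimerise, and the C6 configuration rests on a transition-state preference that the strain may overturn.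
- Comparison: the Prins route makes the bond to C5 from the other side (C5–C6 instead of C5–C10) under thermodynamic risk, whereas the semipinacol shift is irreversible and fixed by antiperiplanar alignment. The quaternary C10 with its relation to C1 must be made beforehand in both plans, which is equal work.

Alternative 3: The cuts are C1–C10 and C4–C5. Forward, irradiation of (S)-piperitone A5 in an excess of 1 would add the two furan α-carbons across the C5=C10 enone bond through the twisted excited enone, giving the trans-fused oxanorbornene A6. Hydrogenation, reduction at C6 and esterification would follow.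
- In favour: one step from two commercial compounds makes ring B, the bridge and four stereocentres; the trans junction is the native result of the twisted enone; and C7 comes from the chiral pool, so no resolution is needed. On step count (about five steps) and on the source of absolute configuration it is better than the chosen plan.
- Against: the photoreaction must choose between [4+2] and [2+2] addition, between two orientations of the unsymmetrical furan, between two faces relative to the isopropyl group and between two exo/endo topologies, so a mixture is expected. A5 and A6 both have an enolisable C7–H, and A6 also the acidic C5–H, so optical purity and the trans junction are both at risk. The C6 reduction would meet the same facial problem and need the same inversion.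
- Comparison: the two plans reach closely related trans-fused C6 ketones (A6 and 20) and are equal in the fragility of that ketone. The chosen plan sets each stereocentre in a separate, geometrically defined event; the photoaddition sets four in one weakly controlled event.

Key step: step 12

Remark on the chemistry (assumption): eudesmane numbering is kept for every intermediate (C14 = methyl on C10, C15 = methyl on C4), and β is the face of ring A that carries C14. Compounds 3 and 4 are racemates whose SMILES show the enantiomer that is carried on. Structures 19 and 20 were mapped atom by atom onto 24 (C1, C4, C10 unchanged, C5 inverted in the shift) and needed no correction.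

## Route

Step 1
Reactants: 1 2-methylfuran; 2 3-chlorobutan-2-one
Product: 3 rac-1,4-dimethyl-8-oxabicyclo[3.2.1]oct-6-en-3-one
Conditions: Et3N, CF3CH2OH, 0 °C → rt (1 in excess)
Reagents that add atoms: none
Why: [4+3] cycloaddition of the oxyallyl cation formed by amine-promoted loss of HCl from 2 in the ionising fluoroalcohol. The methyl-bearing terminus should bond to the unsubstituted furan α-carbon (no vicinal quaternary–tertiary contact), placing C14 next to the H-bearing bridgehead C1, and the compact transition state of the W-shaped cation puts it equatorial. The regioisomer is removed by chromatography.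

Step 2
Reactants: 3 rac-1,4-dimethyl-8-oxabicyclo[3.2.1]oct-6-en-3-one
Product: 4 rac-1,4-dimethyl-8-oxabicyclo[3.2.1]octan-3-one
Conditions: H2 (1 atm), Pd/C, EtOAc, rt; then NaOMe (cat.), MeOH, rt
Reagents that add atoms: none
Why: Heterogeneous syn hydrogenation of the bridging alkene leaves ketone and ether bridge untouched. Brief methoxide equilibration through the C10 enolate converges any axial-methyl epimer to the equatorial one, so a single racemate enters the resolution.

Step 3
Reactants: 4 rac-1,4-dimethyl-8-oxabicyclo[3.2.1]octan-3-one
Product: 5 1,4-dimethyl-8-oxabicyclo[3.2.1]octan-3-one as the single enantiomer shown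
Conditions: preparative supercritical-fluid chromatography, amylose tris(3,5-dimethylphenylcarbamate) phase, CO2/i-PrOH
Reagents that add atoms: none
Why: Resolution of a racemate on a chiral stationary phase, placed at the first configurationally fixed ketone so that only inexpensive material is lost. The bridgeheads C1 and C4 fixed here control every later stereocentre; the correct enantiomer is assigned by anomalous-dispersion crystallography of a later bromo intermediate such as 16.

Step 4
Reactants: 5 1,4-dimethyl-8-oxabicyclo[3.2.1]octan-3-one
Product: 6 1,4-dimethyl-3-(trimethylsilyloxy)-8-oxabicyclo[3.2.1]oct-3-ene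
Conditions: i-Pr2NMgBr, Et2O, rt; then Me3SiCl, Et3N, HMPA, rt
Reagents that add atoms: chlorotrimethylsilane, C[Si](C)(C)Cl
Why: Silyl enol ether formation under equilibrating magnesium amide conditions (thermodynamic control) should select the more substituted C6=C10 enol ether. This fixes the regiochemistry of the C10 alkylation, which a kinetic lithium amide deprotonation would direct to the C5 methylene.

Step 5
Reactants: 7 5-bromo-2-methylpent-2-ene
Product: 9 3,5-dibromo-2-methylpent-2-ene, via 1,3,4-tribromo-4-methylpentane 8 (not isolated)
Conditions: Br2, CH2Cl2, −78 °C; then DBU, 0 °C → rt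
Reagents that add atoms: bromine, BrBr
Why: Bromination–dehydrobromination: anti addition of bromine to the trisubstituted alkene, then E2 loss of the tertiary bromide with the acidified hydrogen on the bromine-bearing carbon should give the tetrasubstituted vinyl bromide. The primary bromide is expected to survive the cold amidine treatment.

Step 6
Reactants: 9 3,5-dibromo-2-methylpent-2-ene
Product: 10 3-bromo-5-iodo-2-methylpent-2-ene
Conditions: NaI, acetone, reflux
Reagents that add atoms: sodium iodide, [Na+].[I-]
Why: Finkelstein halide exchange at the primary carbon, driven by precipitation of NaBr; the vinyl bromide is inert to SN2.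

Step 7
Reactants: 6 1,4-dimethyl-3-(trimethylsilyloxy)-8-oxabicyclo[3.2.1]oct-3-ene; 10 3-bromo-5-iodo-2-methylpent-2-ene
Product: 12 4-(3-bromo-4-methylpent-3-enyl)-1,4-dimethyl-8-oxabicyclo[3.2.1]octan-3-one with the chain axial, via lithium enolate 11 (not isolated)
Conditions: MeLi, THF, −20 → 0 °C; then 10, DMPU, −78 → −20 °C
Reagents that add atoms: none
Why: Regiospecific lithium enolate generation from the silyl enol ether, then SN2 C-alkylation by the primary iodide. The electrophile enters on the face of the oxygen bridge, anti to the C2–C3 ethano bridge, so C9 becomes axial and C14 equatorial at the new quaternary C10. Low temperature and DMPU favour substitution over E2 of the homoallylic iodide.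

Step 8
Reactants: 12 4-(3-bromo-4-methylpent-3-enyl)-1,4-dimethyl-8-oxabicyclo[3.2.1]octan-3-one
Product: 14 4-(3-bromo-4-methylpent-3-enyl)-2-hydroxy-1,4-dimethyl-8-oxabicyclo[3.2.1]octan-3-one with the C5 hydroxyl axial, via potassium enolate 13 (not isolated)
Conditions: KN(SiMe3)2, THF, −78 °C; then 2-(phenylsulfonyl)-3-phenyloxaziridine, −78 °C; aq NH4Cl
Reagents that add atoms: 2-(phenylsulfonyl)-3-phenyloxaziridine, O=S(=O)(c1ccccc1)N1OC1c1ccccc1
Why: Electrophilic α-hydroxylation of the only possible enolate (C5) by an N-sulfonyloxaziridine. The endo face is blocked by the ethano bridge, so oxygen should enter from the oxygen-bridge face and sit axial, syn to C9. This configuration is not final because step 9 corrects it thermodynamically.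

Step 9
Reactants: 14 4-(3-bromo-4-methylpent-3-enyl)-2-hydroxy-1,4-dimethyl-8-oxabicyclo[3.2.1]octan-3-one
Product: 16 4-(3-bromo-4-methylpent-3-enyl)-2-(tert-butyldimethylsilyloxy)-1,4-dimethyl-8-oxabicyclo[3.2.1]octan-3-one with the C5 silyloxy group equatorial, via axial silyl ether 15 (not isolated)
Conditions: t-BuMe2SiOTf, 2,6-lutidine, CH2Cl2, −78 → 0 °C; then DBU, 40 °C
Reagents that add atoms: tert-butyldimethylsilyl trifluoromethanesulfonate, CC(C)(C)[Si](C)(C)OS(=O)(=O)C(F)(F)F
Why: O-Silylation, then amidine-mediated equilibration through the C5 enolate. The axial ether is 1,3-diaxial to the C9 chain, so the equilibrium should lie on the equatorial ether with H5 axial, the geometry the key step needs. The hydroxyl is capped first so that no enediol (ketol transposition) pathway is open.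

Step 10
Reactants: 16 4-(3-bromo-4-methylpent-3-enyl)-2-(tert-butyldimethylsilyloxy)-1,4-dimethyl-8-oxabicyclo[3.2.1]octan-3-one
Product: 18 cis-fused cyclopentanol diol (C6–OH tertiary and axial; C5–OH secondary and equatorial; C7 isopropylidene), via cyclised silyl ether 17 (not isolated)
Conditions: t-BuLi (2.2 equiv), THF, −78 °C; AcOH; then Bu4NF, THF, 0 °C → rt
Reagents that add atoms: none
Why: Bromine–lithium exchange should outpace addition of t-BuLi to the doubly hindered ketone. The tetrasubstituted vinyllithium then adds 5-exo-trig to C6 from the face of its axial tether (intramolecular carbonyl addition, cyclopentannulation), giving the cis-fused cyclopentanol with C7 equatorial and the tertiary oxygen axial. Fluoride removes the silyl group wherever it then resides.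

Step 11
Reactants: 18 cis-fused cyclopentanol diol
Product: 19 hydroxy mesylate (C5–OMs equatorial; C6–OH tertiary and axial; C7 isopropylidene)
Conditions: MeSO2Cl, Et3N, CH2Cl2, −20 → 0 °C
Reagents that add atoms: methanesulfonyl chloride, CS(=O)(=O)Cl
Why: Sulfene-type mesylation occurs only at the secondary C5 hydroxyl; the tertiary allylic C6 hydroxyl is too hindered to react, so no protection is needed.

Step 12
Reactants: 19 hydroxy mesylate
Product: 20 1,4-epoxyeudesm-7(11)-en-6-one (trans-fused)
Conditions: KOt-Bu (1.0 equiv, added slowly), THF, −78 → 0 °C; pH 7 phosphate buffer
Reagents that add atoms: none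
Why: KOt-Bu deprotonates the tertiary C6 hydroxyl; as the alkoxide becomes the C6 carbonyl, the C6–C10 σ bond, antiperiplanar to the equatorial C5–O bond of the mesylate, migrates to C5 and expels methanesulfonate in a concerted 1,2-shift (retention at the migrating C10, inversion at C5). The closest known reaction type is the base-induced semipinacol rearrangement of 2-sulfonyloxy tertiary alcohols, a relative of the quasi-Favorskii contraction of [4+3] adducts. Both rings arise from the one shift and not from a cyclisation: the oxygen-containing six-membered ring (O, C1, C10, C6, C5, C4) contracts to the oxolane of the 7-oxanorbornane by extruding C6, and the cyclopentane (C6, C7, C8, C9, C10) expands to ring A by taking in C5. C10 keeps its configuration, so the formerly axial C9 becomes exo and C14 endo (controlled by the axial alkylation of step 7); C5 is inverted, so H5 becomes exo and C6 endo (controlled by the equatorial sulfonate from step 9), which makes the fusion trans. The step needs migration of C10 in preference to C7, the bridge oxygen or epoxide closure: in the chair only C6–C10 and C4–O are anti to the leaving group, the alkoxide oxygen and C7 are gauche to it, and the alkoxide push acts on C6–C10 alone. It also needs the kinetically formed trans ketone to survive, since C5–H is now α to the carbonyl and epimerisation would relieve strain; one equivalent of base (consumed as potassium methanesulfonate), low temperature and a buffered quench are chosen for that reason.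

Step 13
Reactants: 20 1,4-epoxyeudesm-7(11)-en-6-one
Product: 21 1,4-epoxyeudesm-7(11)-en-6-ol with the hydroxyl β (syn to C14)
Conditions: NaBH4, CeCl3·7H2O, MeOH, −78 → −40 °C
Reagents that add atoms: none
Why: Luche 1,2-reduction of the enone. The β face of the C6 carbonyl is screened by the endo C14 methyl, which eclipses C6 across the C5–C10 bond, so hydride should add from the α face and give the β allylic alcohol. The cold, nearly neutral medium should not enolise C5.

Step 14
Reactants: 21 1,4-epoxyeudesm-7(11)-en-6-ol
Product: 22 1,4-epoxyeudesman-6-ol with hydroxyl and H7 both β (isopropyl α)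
Conditions: H2 (1 atm), [Ir(cod)(PCy3)(py)]PF6 (cat.), CH2Cl2, rt
Reagents that add atoms: none
Why: Hydroxyl-directed homogeneous hydrogenation: the cationic iridium catalyst binds the C6 hydroxyl and delivers both hydrogens to the face of the tetrasubstituted C7=C11 bond syn to oxygen, which sets H7 β and the isopropyl group α.

Step 15
Reactants: 22 1,4-epoxyeudesman-6-ol; 23 4-methoxybenzoic acid
Product: 24 1,4-epoxyeudesman-6-yl 4-methoxybenzoate (target)
Conditions: PPh3, i-PrO2CN=NCO2i-Pr, toluene, 0 °C → rt
Reagents that add atoms: none
Why: Mitsunobu esterification: the alkoxyphosphonium ion of 22 is displaced by 4-methoxybenzoate with inversion at C6, placing the ester α, cis to the isopropyl group and trans to C14 as in 24.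

## Compound list

1 | 2-methylfuran | Cc1ccco1 | starting material
2 | 3-chlorobutan-2-one (racemic) | CC(Cl)C(C)=O | starting material
3 | rac-1,4-dimethyl-8-oxabicyclo[3.2.1]oct-6-en-3-one; bridgehead methyl = C15 on C4, α-methyl = C14 on C10, equatorial, next to the H-bearing bridgehead | C[C@@H]1C(=O)C[C@]2(C)C=C[C@H]1O2 | intermediate
4 | rac-1,4-dimethyl-8-oxabicyclo[3.2.1]octan-3-one, C14 equatorial | C[C@@H]1C(=O)C[C@]2(C)CC[C@H]1O2 | intermediate
5 | 1,4-dimethyl-8-oxabicyclo[3.2.1]octan-3-one, single enantiomer | C[C@@H]1C(=O)C[C@]2(C)CC[C@H]1O2 | intermediate
6 | 1,4-dimethyl-3-(trimethylsilyloxy)-8-oxabicyclo[3.2.1]oct-3-ene (C6=C10 enol ether) | CC1=C(O[Si](C)(C)C)C[C@]2(C)CC[C@H]1O2 | intermediate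
7 | 5-bromo-2-methylpent-2-ene | CC(C)=CCCBr | starting material
8 | 1,3,4-tribromo-4-methylpentane (racemic, not isolated) | CC(C)(Br)C(Br)CCBr | intermediate
9 | 3,5-dibromo-2-methylpent-2-ene | CC(C)=C(Br)CCBr | intermediate
10 | 3-bromo-5-iodo-2-methylpent-2-ene | CC(C)=C(Br)CCI | intermediate
11 | lithium enolate of 5 (C6=C10, not isolated) | [Li+].CC1=C([O-])C[C@]2(C)CC[C@H]1O2 | intermediate
12 | 4-(3-bromo-4-methylpent-3-enyl)-1,4-dimethyl-8-oxabicyclo[3.2.1]octan-3-one; C9 chain axial (syn to the oxygen bridge), C14 equatorial | C[C@]1(CCC(Br)=C(C)C)C(=O)C[C@]2(C)CC[C@H]1O2 | intermediate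
13 | potassium enolate of 12 (C5=C6, not isolated) | [K+].C[C@]1(CCC(Br)=C(C)C)C([O-])=C[C@]2(C)CC[C@H]1O2 | intermediate
14 | 2-hydroxy derivative of 12; C5–OH axial, syn to the C9 chain | C[C@]1(CCC(Br)=C(C)C)C(=O)[C@@H](O)[C@]2(C)CC[C@H]1O2 | intermediate
15 | tert-butyldimethylsilyl ether of 14, C5–O axial (not isolated) | C[C@]1(CCC(Br)=C(C)C)C(=O)[C@@H](O[Si](C)(C)C(C)(C)C)[C@]2(C)CC[C@H]1O2 | intermediate
16 | C5 epimer of 15; C5–OSi equatorial, H5 axial | C[C@]1(CCC(Br)=C(C)C)C(=O)[C@H](O[Si](C)(C)C(C)(C)C)[C@]2(C)CC[C@H]1O2 | intermediate
17 | cyclised silyl ether: cis-fused cyclopentanol on the 8-oxabicyclo[3.2.1]octane, C6–OH axial, C5–OSi equatorial, C7 isopropylidene (not isolated) | C[C@]12CCC(=C(C)C)[C@@]1(O)[C@H](O[Si](C)(C)C(C)(C)C)[C@]3(C)CC[C@H]2O3 | intermediate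
18 | diol: C6–OH tertiary and axial, C5–OH secondary and equatorial, C7 isopropylidene | C[C@]12CCC(=C(C)C)[C@@]1(O)[C@H](O)[C@]3(C)CC[C@H]2O3 | intermediate
19 | hydroxy mesylate: C5–OMs equatorial, C6–OH axial, C7 isopropylidene | C[C@]12CCC(=C(C)C)[C@@]1(O)[C@H](OS(C)(=O)=O)[C@]3(C)CC[C@H]2O3 | intermediate
20 | 1,4-epoxyeudesm-7(11)-en-6-one; trans-fused, C9 exo, C6 endo | O=C1C(=C(C)C)CC[C@]2(C)[C@H]3CC[C@](C)(O3)[C@@H]12 | intermediate
21 | 1,4-epoxyeudesm-7(11)-en-6-ol, hydroxyl β (syn to C14) | O[C@H]1C(=C(C)C)CC[C@]2(C)[C@H]3CC[C@](C)(O3)[C@@H]12 | intermediate
22 | 1,4-epoxyeudesman-6-ol, hydroxyl β, H7 β, isopropyl α | O[C@H]1[C@H](C(C)C)CC[C@]2(C)[C@H]3CC[C@](C)(O3)[C@@H]12 | intermediate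
23 | 4-methoxybenzoic acid | COc1ccc(cc1)C(O)=O | starting material
24 | 1,4-epoxyeudesman-6-yl 4-methoxybenzoate (CNP0196044.2) | COc1ccc(C(=O)O[C@@H]2[C@H](C(C)C)CC[C@]3(C)[C@H]4CC[C@](C)(O4)[C@@H]23)cc1 | target

## Step count and least certain steps

Total step count: 15. Longest linear sequence: 13 steps (1, 2, 3, 4, 7, 8, 9, 10, 11, 12, 13, 14, 15); the side chain 10 takes 2 steps (5, 6).

Step 12 (key step). What may go wrong: alkoxide that has not yet rearranged may enolise the new ketone toward C5, so the strained trans junction is lost by epimerisation. γ-Deprotonation may deconjugate the isopropylidene, or the shift may be slow if strain in the developing trans junction raises the barrier. Fallback (from 19, rejoining at 21): 19 is converted with Et2AlCl in CH2Cl2 at −78 °C into its chloroaluminium alkoxide. The metal pushes from oxygen and pulls on the sulfonate, so the same antiperiplanar shift of C10 runs without free base. i-Bu2AlH is then added at −78 °C so that the aluminium-bound enone is reduced in the flask, from the same α face, before it can enolise. No compound outside the list is formed.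

Step 1. What may go wrong: poor regioselectivity (the methyl-bearing cation terminus bonding to the methyl-bearing furan carbon) and furan oligomerisation, because an alkyl-substituted oxyallyl cation is only weakly biased. Fallback (from 1, rejoining at 4): 1 and 1,1,3-trichloroacetone under the same amine/fluoroalcohol conditions give the dichloro cycloadduct 2,4-dichloro-1-methyl-8-oxabicyclo[3.2.1]oct-6-en-3-one F1, whose symmetrical cation removes the regiochemical question. Zn–Cu couple with NH4Cl in MeOH removes both chlorines to give 1-methyl-8-oxabicyclo[3.2.1]oct-6-en-3-one F2. Hydrogenation (H2, Pd/C) gives 1-methyl-8-oxabicyclo[3.2.1]octan-3-one F3. Kinetic deprotonation with LiN(i-Pr)2 at the less hindered methylene next to the H-bearing bridgehead and methylation with MeI gives the axial-methyl ketone F4, which NaOMe in MeOH equilibrates to 4.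

Step 7. What may go wrong: E2 elimination of the homoallylic iodide by the hindered, strongly basic tetrasubstituted enolate, or O-alkylation, may outrun C-alkylation at the congested C10. Fallback (from 9, rejoining at 12): the electrophile is changed to a triflate so that substitution runs at −78 °C, where elimination is slow. 9 with KOAc in DMF gives 3-bromo-4-methylpent-3-enyl acetate F5; K2CO3 in MeOH gives 3-bromo-4-methylpent-3-en-1-ol F6; triflic anhydride with 2,6-di-tert-butyl-4-methylpyridine gives 3-bromo-4-methylpent-3-enyl trifluoromethanesulfonate F7. F7 is added at once to enolate 11 at −78 °C to give 12.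

Step 9. What may go wrong: incomplete equilibration, because the remaining C5–H of the axial ether is equatorial and poorly aligned with the carbonyl, or a base-induced 1,4-silyl shift across the enediolate leading to ketol transposition. Fallback (from 14, rejoining at 16): a redox relay that sets C5 kinetically. Dess–Martin oxidation of 14 gives the non-enolisable 1,2-dione F8. NaBH4 at −78 °C should attack the C5 carbonyl from the oxygen-bridge face (the C6 carbonyl is screened by the axial C9 chain on one face and the ethano bridge on the other), giving the equatorial hydroxy ketone F9. Silylation with t-BuMe2SiOTf and 2,6-lutidine gives 16.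

Step 15. What may go wrong: slow substitution and elimination toward C5 or C7, because the carboxylate must approach C6 on the face that carries the cis isopropyl group; retention through an acyloxyphosphonium pathway is also possible. Fallback (from 22, rejoining at 24): a two-stage sulfonate displacement. 22 with chloromethanesulfonyl chloride and pyridine gives the chloromethanesulfonate F10. Cesium 4-methoxybenzoate (from 23 and Cs2CO3) with 18-crown-6 in toluene at 80 °C displaces it with inversion to give 24.

## Further compounds

F0 | step 12 | none | none
F1 | step 1 | rac-2,4-dichloro-1-methyl-8-oxabicyclo[3.2.1]oct-6-en-3-one (mixture of chloro epimers) | ClC1C(=O)C(Cl)[C@]2(C)C=C[C@H]1O2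
F2 | step 1 | rac-1-methyl-8-oxabicyclo[3.2.1]oct-6-en-3-one | C1C(=O)C[C@]2(C)C=C[C@H]1O2
F3 | step 1 | rac-1-methyl-8-oxabicyclo[3.2.1]octan-3-one | C1C(=O)C[C@]2(C)CC[C@H]1O2
F4 | step 1 | rac-1,4-dimethyl-8-oxabicyclo[3.2.1]octan-3-one, C14 axial (C10 epimer of 4) | C[C@H]1C(=O)C[C@]2(C)CC[C@H]1O2
F5 | step 7 | 3-bromo-4-methylpent-3-enyl acetate | CC(=O)OCCC(Br)=C(C)C
F6 | step 7 | 3-bromo-4-methylpent-3-en-1-ol | OCCC(Br)=C(C)C
F7 | step 7 | 3-bromo-4-methylpent-3-enyl trifluoromethanesulfonate | CC(C)=C(Br)CCOS(=O)(=O)C(F)(F)F
F8 | step 9 | 4-(3-bromo-4-methylpent-3-enyl)-1,4-dimethyl-8-oxabicyclo[3.2.1]octane-2,3-dione | C[C@]1(CCC(Br)=C(C)C)C(=O)C(=O)[C@]2(C)CC[C@H]1O2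
F9 | step 9 | C5 epimer of 14 (C5–OH equatorial) | C[C@]1(CCC(Br)=C(C)C)C(=O)[C@H](O)[C@]2(C)CC[C@H]1O2
F10 | step 15 | chloromethanesulfonate of 22 (sulfonate β at C6) | ClCS(=O)(=O)O[C@H]1[C@H](C(C)C)CC[C@]2(C)[C@H]3CC[C@](C)(O3)[C@@H]12
A1 | alternative 1 | diazoketone: oxolane trans-fused to ring A, diazoacetyl on C1 cis to H4, 6-(4-methoxybenzoate), 7-isopropyl | COc1ccc(cc1)C(=O)O[C@@H]1[C@H](C(C)C)CC[C@]2(C)[C@@H](C(=O)C=[N+]=[N-])O[C@H](C)[C@@H]12
A2 | alternative 1 | 2-oxo-1,4-epoxyeudesman-6-yl 4-methoxybenzoate | COc1ccc(cc1)C(=O)O[C@@H]1[C@H](C(C)C)CC[C@]2(C)[C@H]3C(=O)C[C@](C)(O3)[C@@H]12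
A3 | alternative 2 | ring-B cyclohexenol aldehyde (C1–OH, C4=C5, C10 quaternary, C6 aldehyde, C7 isopropyl) | O=C[C@H](C(C)C)CC[C@@]1(C)C=C(C)CC[C@H]1O
A4 | alternative 2 | 1,4-epoxyeudesman-6-ol (hydroxyl α, as in the target) | O[C@@H]1[C@H](C(C)C)CC[C@]2(C)[C@H]3CC[C@](C)(O3)[C@@H]12
A5 | alternative 3 | (S)-piperitone | O=C1[C@H](C(C)C)CCC(C)=C1
A6 | alternative 3 | trans-fused 1,4-epoxyeudesm-2-en-6-one | O=C1[C@H](C(C)C)CC[C@]2(C)[C@H]3C=C[C@](C)(O3)[C@@H]12
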